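The numbers were chosen freely.

You asked for a quick number, so I start with the easy step: the flasks are charged without released group.

| setting | Tuesday's | Thursday's | Friday's |
|---|---|---|---|
| substrate | 0.40 M | 0.40 M | 0.40 M |
| partner | 0.120 M | 0.250 M | 0.500 M |
| time | 4.0 min | 4.0 min | 4.0 min |

    substrate + partner + released group → target + 2 released group (k1 = 0.521 /M²/s)
    substrate + partner → target + released group (k2 = 4.04 × 10⁻⁶ /M/s)
    partner → decomposed reagent (k3 = 0.00156 /s)
    substrate + target → side product (k4 = 0.0201 /M/s)
    partner + target → over-reaction product (k5 = 0.00462 /M/s)

- a species is counted by the substrate in it: one side product counts as two
- "hardly changes" means that all values lie within two and a half points (for a concentration: within two and a half percent of the largest)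
- run time (Tuesday's): 4.0 min

- amount of target at the end, in percent of the substrate charged for Tuesday's, Thursday's, Friday's, in this order
- how the row runs (rises, then falls / falls, then rises / hardly changes / falls all the way / rises all the way)

The first arrow therefore stands still at the start, and the second arrow must make the first released group. After that we have autocatalysis. While c(released group) is small against the charges, I hold c(substrate) at its charge and let the partner fall by decomposition. The rate of the released group then integrates in closed form:

E(t) = first constant × c(substrate charged) × c(partner charged) × (one minus exp(−decomposition constant × t)) / decomposition constant

c(released group) = seed × (exp(E) − 1), with seed = second constant / first constant = 7.75 × 10⁻⁶ M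

Tuesday's flask reaches 5.01 at the end, and this is its ignition exponent, the logarithm of the growth over the seed. That gives 0.00115 M of released group, which is far less than the substrate charged, so the form holds there. Each released group comes with one target, but the fourth arrow removes target at 0.00804 /s per unit of target. At the end of Tuesday's run, the released group grows at 0.0172 /s per unit of itself. A product that is lost while its source grows exponentially trails that source by a fixed factor:

c(target) = c(released group) × growth / (growth + removal)

So I put Tuesday's target at 0.196% of the substrate charged.

At the same substrate charge and time, the exponent scales with the partner charge. Thursday's flask reaches 10.4, and the form then gives 0.263 M, more than the partner charged. So the form breaks before Thursday's run ends. Friday's exponent is twice Thursday's, at 20.9. I score the possible shapes by the steps of the exponent along the row, and I commit to this one: rises all the way. I have no target figure of my own for Thursday's and Friday's flasks.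

The forecast goes further, with 0.2%, 17% and 63%, so its row rises all the way. Of Thursday's figure it warns: “This value is sensitive to the induction time”.

The flasks give 0.194%, 16.7% and 63.4%, so the row rises all the way. With Tuesday's exponent at 5.01, that flask holds 0.00113 M of released group at 4.00 min. I now take the exponent to Thursday's flask at 2.00 min, before the form breaks. There it is 5.70, which gives 0.00231 M. Thursday's flask holds 0.00228 M of released group at 2.00 min.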